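**Retrosynthetic overview**
1. Target ⇐ late angeloylation of the C5 hydroxyl and C9 desilylation; the (E)-butenoyl chain comes from a C1 carbaldehyde (alkenylchromium addition, oxidation), and the C1 tertiary alcohol from dihydroxylation of a C1 exocyclic methylene.
2. γ-Lactone (second ring) ⇐ intramolecular opening of a C5–C6 epoxy ketone by the C12 carboxyl, which makes C5–O/C6–O trans and the lactone cis-fused.
3. Cycloheptenone (first ring) ⇐ ring-closing metathesis of an acyclic vinyl ketone / propenyl diene.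
4. Acyclic chain ⇐ Evans syn-aldol forming C9–C10 between aldehyde 15 (C6–C9, C11–C13) and propionimide 16 (C1, C10, C14); this is the fragment union.
5. Aldehyde 15 ⇐ Ireland–Claisen rearrangement of an (S,E)-allylic propanoate made from but-3-yn-1-ol via Noyori reduction.

Convention: in the comments C1 = ring carbon bearing OH and the butenoyl group, C5 = CH–O(angelate), C6 = CH–O(lactone), C7 = ring-fusion CH, C8 = CH2, C9 = CH–OH, C10 = CH–CH3, C11 = lactone CH–CH3, C12 = lactone C=O. Systematic names use cyclohepta[b]furan numbering.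

**Route**

Step 1
Reactants: 1 but-3-yn-1-ol
Product: 2 tert-butyl(but-3-yn-1-yloxy)dimethylsilane
Conditions: t-BuMe2SiCl, imidazole, DMF, rt
Reagents that add atoms: tert-butyldimethylsilyl chloride, CC(C)(C)[Si](C)(C)Cl
Why: Imidazole-promoted silylation of a primary alcohol is quantitative and creates no stereocentre.

Step 2
Reactants: 2 silyl ether; 3 N-methoxy-N-methylacetamide
Product: 5 6-[(tert-butyldimethylsilyl)oxy]hex-3-yn-2-one, via lithium acetylide 4 (not isolated)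
Conditions: n-BuLi, THF, −78 °C; then 3, −78 → 0 °C; aq NH4Cl
Reagents that add atoms: none
Why: Weinreb-amide acylation of a lithium acetylide stops at the ynone because the chelated tetrahedral adduct survives until work-up.

Step 3
Reactants: 5 ynone
Product: 6 (2S)-6-[(tert-butyldimethylsilyl)oxy]hex-3-yn-2-ol
Conditions: Ru[(S,S)-TsNCHPhCHPhNH](η6-p-cymene) (1 mol %), i-PrOH, rt
Reagents that add atoms: none
Why: Noyori asymmetric transfer hydrogenation of an ynone, in which the alkynyl group plays the role of the aryl group of acetophenone, so the (S,S)-catalyst gives the (S)-carbinol in high ee (the (R,R)-catalyst gives the antipode).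

Step 4
Reactants: 6 propargylic alcohol
Product: 7 (2S,3E)-6-[(tert-butyldimethylsilyl)oxy]hex-3-en-2-ol
Conditions: NaAlH2(OCH2CH2OMe)2, THF, 0 °C → rt
Reagents that add atoms: none
Why: Alkoxide-directed trans-hydroalumination of a propargylic alcohol gives only the E-alkene and leaves the carbinol centre untouched.

Step 5
Reactants: 7 allylic alcohol; 8 propanoyl chloride
Product: 9 (2S,3E)-6-[(tert-butyldimethylsilyl)oxy]hex-3-en-2-yl propanoate
Conditions: pyridine, DMAP (cat.), CH2Cl2, 0 °C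
Reagents that add atoms: none
Why: Simple O-acylation of a secondary alcohol with retention at the carbinol carbon.

Step 6
Reactants: 9 allylic propanoate
Product: 12 (2R,3R)-5-[(tert-butyldimethylsilyl)oxy]-2-methyl-3-[(1E)-prop-1-en-1-yl]pentanoic acid, via silyl ketene acetal 10 (not isolated), via trimethylsilyl ester 11 (not isolated)
Conditions: LiN(i-Pr)2, THF, −78 °C; Me3SiCl, −78 °C → rt, then 55 °C; 1 M NaOH, then pH 4
Reagents that add atoms: none
Why: Ireland–Claisen rearrangement: the kinetic E-enolate (THF, no HMPA) gives the (E)-silyl ketene acetal, and a chair transition state with the carbinol methyl equatorial transfers the C–O chirality suprafacially to C7 and sets C11 (expected dr about 9:1, new alkene E).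

Step 7
Reactants: 12 acid
Product: 13 tert-butyl (2R,3R)-5-[(tert-butyldimethylsilyl)oxy]-2-methyl-3-[(1E)-prop-1-en-1-yl]pentanoate
Conditions: O-tert-butyl-N,N'-diisopropylisourea, CH2Cl2, rt
Reagents that add atoms: O-tert-butyl-N,N'-diisopropylisourea, CC(C)NC(=NC(C)C)OC(C)(C)C
Why: Neutral isourea O-alkylation gives the tert-butyl ester without epimerising the α-centre; this ester resists the later aluminium amide and Grignard steps.

Step 8
Reactants: 13 silyl ether
Product: 14 tert-butyl (2R,3R)-5-hydroxy-2-methyl-3-[(1E)-prop-1-en-1-yl]pentanoate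
Conditions: HF·pyridine, pyridine, THF, 0 °C → rt
Reagents that add atoms: none
Why: Buffered fluoride desilylation frees the primary alcohol under conditions too mild to lactonise the hindered tert-butyl ester.

Step 9
Reactants: 14 alcohol
Product: 15 tert-butyl (2R,3R)-2-methyl-5-oxo-3-[(1E)-prop-1-en-1-yl]pentanoate
Conditions: Dess–Martin periodinane, CH2Cl2, rt
Reagents that add atoms: none
Why: Dess–Martin oxidation gives the aldehyde, whose only nearby stereocentre is β and cannot epimerise.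

Step 10
Reactants: 15 aldehyde; 16 (4S)-4-benzyl-3-propanoyl-1,3-oxazolidin-2-one
Product: 18 tert-butyl (2R,3R,5R,6S)-7-[(4S)-4-benzyl-2-oxo-1,3-oxazolidin-3-yl]-5-hydroxy-2,6-dimethyl-7-oxo-3-[(1E)-prop-1-en-1-yl]heptanoate, via boron enolate 17 (not isolated)
Conditions: 16, n-Bu2BOTf, i-Pr2NEt, CH2Cl2, −78 → 0 °C; then 15, −78 → 0 °C; pH 7 buffer, MeOH, H2O2, 0 °C
Reagents that add atoms: none
Why: Intermolecular Evans syn-aldol joining the two fragments at C9–C10: the Z-boron enolate reacts through a Zimmerman–Traxler chair with auxiliary-controlled facial selectivity, giving the (2S,3R)-syn pattern (C10 S, C9 R).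

Step 11
Reactants: 18 aldol adduct
Product: 19 tert-butyl (2R,3R,5R,6S)-5-hydroxy-7-[methoxy(methyl)amino]-2,6-dimethyl-7-oxo-3-[(1E)-prop-1-en-1-yl]heptanoate
Conditions: MeONHMe·HCl, AlMe3, THF, −20 → 0 °C; 0.5 M HCl work-up
Reagents that add atoms: N,O-dimethylhydroxylamine hydrochloride, CNOC.Cl
Why: Weinreb transamidation by the aluminium amide, assisted by the free β-hydroxyl, cleaves the exocyclic imide carbonyl selectively over the hindered tert-butyl ester without epimerisation.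

Step 12
Reactants: 19 hydroxy amide
Product: 20 tert-butyl (2R,3R,5R,6S)-7-[methoxy(methyl)amino]-2,6-dimethyl-7-oxo-3-[(1E)-prop-1-en-1-yl]-5-[(triisopropylsilyl)oxy]heptanoate
Conditions: i-Pr3SiOTf, 2,6-lutidine, CH2Cl2, 0 °C
Reagents that add atoms: triisopropylsilyl trifluoromethanesulfonate, CC(C)[Si](OS(=O)(=O)C(F)(F)F)(C(C)C)C(C)C
Why: Silyl triflate protection gives a C9 ether robust enough for the later trifluoroacetic acid step and prevents retro-aldol.

Step 13
Reactants: 20 Weinreb amide; 21 vinylmagnesium bromide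
Product: 22 tert-butyl (2R,3R,5R,6S)-2,6-dimethyl-7-oxo-3-[(1E)-prop-1-en-1-yl]-5-[(triisopropylsilyl)oxy]non-8-enoate
Conditions: THF, 0 °C; inverse quench into cold 1 M HCl
Reagents that add atoms: none
Why: Grignard addition to a Weinreb amide stops at the chelate and gives the vinyl ketone, the acidic quench preventing conjugate addition of the liberated amine.

Step 14
Reactants: 22 diene
Product: 23 tert-butyl (2R)-2-[(1R,5S,6R)-5-methyl-4-oxo-6-[(triisopropylsilyl)oxy]cyclohept-2-en-1-yl]propanoate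
Conditions: second-generation Grubbs catalyst (H2IMes)(PCy3)Cl2Ru=CHPh (5 mol %), CH2Cl2 (2 mM), 40 °C
Reagents that add atoms: none
Why: Ring-closing metathesis of a 1,8-diene forms the seven-membered enone with loss of propene and touches no stereocentre.

Step 15
Reactants: 23 cycloheptenone
Product: 24 tert-butyl (2R)-2-[(1S,2S,4R,5S,7S)-5-methyl-6-oxo-4-[(triisopropylsilyl)oxy]-8-oxabicyclo[5.1.0]octan-2-yl]propanoate
Conditions: t-BuOOH, BnNMe3OH (cat.), THF, 0 °C
Reagents that add atoms: tert-butyl hydroperoxide, CC(C)(C)OO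
Why: Weitz–Scheffer nucleophilic epoxidation: the hydroperoxide adds to C6 anti to the adjacent C7 side chain, so the oxirane lies trans to that chain (C5–O in its final configuration, C6–O awaiting inversion).

Step 16
Reactants: 24 epoxy ketone
Product: 26 (3R,3aS,5R,6S,8S,8aR)-8-hydroxy-3,6-dimethyl-5-[(triisopropylsilyl)oxy]hexahydro-2H-cyclohepta[b]furan-2,7(3H)-dione, via epoxy acid 25 (not isolated)
Conditions: CF3CO2H, CH2Cl2, 0 °C → rt
Reagents that add atoms: none
Why: Acidolysis of the tert-butyl ester is followed by 5-exo opening of the protonated oxirane at C6 (the carbon remote from the carbonyl; attack at C5 would need a bridged δ-lactone), and the inversion there gives the cis-fused γ-lactone with the C5 hydroxyl retained.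

Step 17
Reactants: 26 hydroxy ketone
Product: 27 (3R,3aS,5R,6S,8S,8aR)-3,6-dimethyl-8-[(triethylsilyl)oxy]-5-[(triisopropylsilyl)oxy]hexahydro-2H-cyclohepta[b]furan-2,7(3H)-dione
Conditions: Et3SiCl, imidazole, DMF, 0 °C
Reagents that add atoms: chlorotriethylsilane, CC[Si](Cl)(CC)CC
Why: Mild silylation caps the α-ketol before it can tautomerise and supplies a bulky allylic oxygen substituent for step 19.

Step 18
Reactants: 27 ketone; 28 dibromomethane
Product: 29 (3R,3aS,5R,6R,8R,8aR)-3,6-dimethyl-7-methylidene-8-[(triethylsilyl)oxy]-5-[(triisopropylsilyl)oxy]octahydro-2H-cyclohepta[b]furan-2-one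
Conditions: Zn, CH2Br2, TiCl4, THF (reagent pre-formed at 5 °C); then 27, CH2Cl2, 0 °C → rt
Reagents that add atoms: none
Why: Lombardo–Takai methylenation is non-basic, so the hindered ketone is methylenated without C10 epimerisation or β-elimination of the lactone oxygen, and the lactone carbonyl is not attacked.

Step 19
Reactants: 29 exocyclic alkene
Product: 30 (3R,3aS,5R,6S,7R,8S,8aR)-7-hydroxy-7-(hydroxymethyl)-3,6-dimethyl-8-[(triethylsilyl)oxy]-5-[(triisopropylsilyl)oxy]octahydro-2H-cyclohepta[b]furan-2-one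
Conditions: OsO4 (5 mol %), N-methylmorpholine N-oxide, acetone/H2O, rt
Reagents that add atoms: N-methylmorpholine N-oxide, C[N+]1([O-])CCOCC1; water, O
Why: Upjohn dihydroxylation in which OsO4 approaches anti to the allylic C5 silyloxy group (Kishi's empirical rule, reinforced by the C9 silyl ether on the same face), placing the new tertiary hydroxyl cis to the C10 methyl as the target requires.

Step 20
Reactants: 30 diol
Product: 31 (3R,3aS,5R,6S,7S,8S,8aR)-7-hydroxy-3,6-dimethyl-2-oxo-8-[(triethylsilyl)oxy]-5-[(triisopropylsilyl)oxy]octahydro-2H-cyclohepta[b]furan-7-carbaldehyde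
Conditions: SO3·pyridine, DMSO, i-Pr2NEt, CH2Cl2, 0 °C
Reagents that add atoms: none
Why: Parikh–Doering oxidation converts only the primary alcohol (the tertiary one is inert) and, unlike periodate-type oxidants, does not cleave the 1,2-diol.

Step 21
Reactants: 31 aldehyde; 32 (1E)-1-bromoprop-1-ene
Product: 33 (3R,3aS,5R,6S,7R,8S,8aR)-7-hydroxy-7-[(2E)-1-hydroxybut-2-en-1-yl]-3,6-dimethyl-8-[(triethylsilyl)oxy]-5-[(triisopropylsilyl)oxy]octahydro-2H-cyclohepta[b]furan-2-one (both carbinol epimers)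
Conditions: CrCl2, NiCl2 (1 mol %), DMF, rt
Reagents that add atoms: none
Why: Nozaki–Hiyama–Kishi addition: the alkenylchromium reagent adds to the aldehyde chemoselectively in the presence of the lactone and free hydroxyl with retention of E geometry, and the new carbinol configuration is irrelevant because it is oxidised next.

Step 22
Reactants: 33 allylic alcohol
Product: 34 (3R,3aS,5R,6S,7S,8S,8aR)-7-[(2E)-but-2-enoyl]-7-hydroxy-3,6-dimethyl-8-[(triethylsilyl)oxy]-5-[(triisopropylsilyl)oxy]octahydro-2H-cyclohepta[b]furan-2-one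
Conditions: Dess–Martin periodinane, CH2Cl2, rt
Reagents that add atoms: none
Why: Dess–Martin oxidation of the secondary allylic alcohol gives the α-hydroxy enone without touching the tertiary alcohol or the E-alkene.

Step 23
Reactants: 34 bis-silyl ether
Product: 35 (3R,3aS,5R,6S,7S,8S,8aR)-7-[(2E)-but-2-enoyl]-7,8-dihydroxy-3,6-dimethyl-5-[(triisopropylsilyl)oxy]octahydro-2H-cyclohepta[b]furan-2-one
Conditions: HF·pyridine, pyridine, THF, 0 °C
Reagents that add atoms: none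
Why: Selective desilylation: a triethylsilyl ether is cleaved by buffered HF far faster than a triisopropylsilyl ether, so only the C5 hydroxyl is freed.

Step 24
Reactants: 35 diol; 36 angelic acid [(2Z)-2-methylbut-2-enoic acid]
Product: 38 (3R,3aS,5R,6S,7S,8S,8aR)-7-[(2E)-but-2-enoyl]-7-hydroxy-3,6-dimethyl-2-oxo-5-[(triisopropylsilyl)oxy]octahydro-2H-cyclohepta[b]furan-8-yl (2Z)-2-methylbut-2-enoate, via mixed anhydride 37 (not isolated)
Conditions: 36, 2,4,6-trichlorobenzoyl chloride, Et3N, toluene, rt; then 35, 75 °C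
Reagents that add atoms: none
Why: Yamaguchi esterification through the mixed anhydride acylates the secondary C5 hydroxyl (the tertiary one is unreactive), and omitting DMAP avoids isomerisation of the angelate to the tiglate.

Step 25
Reactants: 38 silyl ether
Product: 39 (3R,3aS,5R,6S,7S,8S,8aR)-7-[(2E)-but-2-enoyl]-5,7-dihydroxy-3,6-dimethyl-2-oxooctahydro-2H-cyclohepta[b]furan-8-yl (2Z)-2-methylbut-2-enoate
Conditions: HF·pyridine, THF, rt
Reagents that add atoms: none
Why: Acidic fluoride desilylation frees the C9 hydroxyl without base, so the angelate, the enone, the tertiary ketol and the epimerisable lactone α-centre are preserved.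

**Compound list**
1 | but-3-yn-1-ol | C#CCCO | starting material
2 | tert-butyl(but-3-yn-1-yloxy)dimethylsilane | C#CCCO[Si](C)(C)C(C)(C)C | intermediate
3 | N-methoxy-N-methylacetamide | CC(=O)N(C)OC | starting material
4 | {4-[(tert-butyldimethylsilyl)oxy]but-1-yn-1-yl}lithium | [Li]C#CCCO[Si](C)(C)C(C)(C)C | intermediate
5 | 6-[(tert-butyldimethylsilyl)oxy]hex-3-yn-2-one | CC(=O)C#CCCO[Si](C)(C)C(C)(C)C | intermediate
6 | (2S)-6-[(tert-butyldimethylsilyl)oxy]hex-3-yn-2-ol | C[C@H](O)C#CCCO[Si](C)(C)C(C)(C)C | intermediate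
7 | (2S,3E)-6-[(tert-butyldimethylsilyl)oxy]hex-3-en-2-ol | C[C@H](O)/C=C/CCO[Si](C)(C)C(C)(C)C | intermediate
8 | propanoyl chloride | CCC(=O)Cl | starting material
9 | (2S,3E)-6-[(tert-butyldimethylsilyl)oxy]hex-3-en-2-yl propanoate | CCC(=O)O[C@@H](C)/C=C/CCO[Si](C)(C)C(C)(C)C | intermediate
10 | (E)-trimethylsilyl ketene acetal of 9 (methyl trans to OSiMe3) | C/C=C(/O[Si](C)(C)C)O[C@@H](C)/C=C/CCO[Si](C)(C)C(C)(C)C | intermediate
11 | trimethylsilyl (2R,3R)-5-[(tert-butyldimethylsilyl)oxy]-2-methyl-3-[(1E)-prop-1-en-1-yl]pentanoate | C[Si](C)(C)OC(=O)[C@H](C)[C@@H](/C=C/C)CCO[Si](C)(C)C(C)(C)C | intermediate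
12 | (2R,3R)-5-[(tert-butyldimethylsilyl)oxy]-2-methyl-3-[(1E)-prop-1-en-1-yl]pentanoic acid | OC(=O)[C@H](C)[C@@H](/C=C/C)CCO[Si](C)(C)C(C)(C)C | intermediate
13 | tert-butyl (2R,3R)-5-[(tert-butyldimethylsilyl)oxy]-2-methyl-3-[(1E)-prop-1-en-1-yl]pentanoate | CC(C)(C)OC(=O)[C@H](C)[C@@H](/C=C/C)CCO[Si](C)(C)C(C)(C)C | intermediate
14 | tert-butyl (2R,3R)-5-hydroxy-2-methyl-3-[(1E)-prop-1-en-1-yl]pentanoate | CC(C)(C)OC(=O)[C@H](C)[C@@H](/C=C/C)CCO | intermediate
15 | tert-butyl (2R,3R)-2-methyl-5-oxo-3-[(1E)-prop-1-en-1-yl]pentanoate | CC(C)(C)OC(=O)[C@H](C)[C@@H](/C=C/C)CC=O | intermediate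
16 | (4S)-4-benzyl-3-propanoyl-1,3-oxazolidin-2-one | CCC(=O)N1[C@@H](Cc2ccccc2)COC1=O | starting material
17 | (4S)-4-benzyl-3-{(1Z)-1-[(dibutylboranyl)oxy]prop-1-en-1-yl}-1,3-oxazolidin-2-one | C/C=C(\OB(CCCC)CCCC)N1[C@@H](Cc2ccccc2)COC1=O | intermediate
18 | tert-butyl (2R,3R,5R,6S)-7-[(4S)-4-benzyl-2-oxo-1,3-oxazolidin-3-yl]-5-hydroxy-2,6-dimethyl-7-oxo-3-[(1E)-prop-1-en-1-yl]heptanoate | CC(C)(C)OC(=O)[C@H](C)[C@@H](/C=C/C)C[C@@H](O)[C@H](C)C(=O)N1[C@@H](Cc2ccccc2)COC1=O | intermediate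
19 | tert-butyl (2R,3R,5R,6S)-5-hydroxy-7-[methoxy(methyl)amino]-2,6-dimethyl-7-oxo-3-[(1E)-prop-1-en-1-yl]heptanoate | CC(C)(C)OC(=O)[C@H](C)[C@@H](/C=C/C)C[C@@H](O)[C@H](C)C(=O)N(C)OC | intermediate
20 | tert-butyl (2R,3R,5R,6S)-7-[methoxy(methyl)amino]-2,6-dimethyl-7-oxo-3-[(1E)-prop-1-en-1-yl]-5-[(triisopropylsilyl)oxy]heptanoate | CC(C)(C)OC(=O)[C@H](C)[C@@H](/C=C/C)C[C@@H](O[Si](C(C)C)(C(C)C)C(C)C)[C@H](C)C(=O)N(C)OC | intermediate
21 | vinylmagnesium bromide | C=C[Mg]Br | starting material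
22 | tert-butyl (2R,3R,5R,6S)-2,6-dimethyl-7-oxo-3-[(1E)-prop-1-en-1-yl]-5-[(triisopropylsilyl)oxy]non-8-enoate | CC(C)(C)OC(=O)[C@H](C)[C@@H](/C=C/C)C[C@@H](O[Si](C(C)C)(C(C)C)C(C)C)[C@H](C)C(=O)C=C | intermediate
23 | tert-butyl (2R)-2-[(1R,5S,6R)-5-methyl-4-oxo-6-[(triisopropylsilyl)oxy]cyclohept-2-en-1-yl]propanoate | C1=C[C@H]([C@@H](C)C(=O)OC(C)(C)C)C[C@@H](O[Si](C(C)C)(C(C)C)C(C)C)[C@H](C)C1=O | intermediate
24 | tert-butyl (2R)-2-[(1S,2S,4R,5S,7S)-5-methyl-6-oxo-4-[(triisopropylsilyl)oxy]-8-oxabicyclo[5.1.0]octan-2-yl]propanoate | [C@H]12O[C@H]1[C@H]([C@@H](C)C(=O)OC(C)(C)C)C[C@@H](O[Si](C(C)C)(C(C)C)C(C)C)[C@H](C)C2=O | intermediate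
25 | (2R)-2-[(1S,2S,4R,5S,7S)-5-methyl-6-oxo-4-[(triisopropylsilyl)oxy]-8-oxabicyclo[5.1.0]octan-2-yl]propanoic acid | [C@H]12O[C@H]1[C@H]([C@@H](C)C(=O)O)C[C@@H](O[Si](C(C)C)(C(C)C)C(C)C)[C@H](C)C2=O | intermediate
26 | (3R,3aS,5R,6S,8S,8aR)-8-hydroxy-3,6-dimethyl-5-[(triisopropylsilyl)oxy]hexahydro-2H-cyclohepta[b]furan-2,7(3H)-dione | O[C@H]1[C@@H]2OC(=O)[C@H](C)[C@@H]2C[C@@H](O[Si](C(C)C)(C(C)C)C(C)C)[C@H](C)C1=O | intermediate
27 | (3R,3aS,5R,6S,8S,8aR)-3,6-dimethyl-8-[(triethylsilyl)oxy]-5-[(triisopropylsilyl)oxy]hexahydro-2H-cyclohepta[b]furan-2,7(3H)-dione | CC[Si](CC)(CC)O[C@H]1[C@@H]2OC(=O)[C@H](C)[C@@H]2C[C@@H](O[Si](C(C)C)(C(C)C)C(C)C)[C@H](C)C1=O | intermediate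
28 | dibromomethane | BrCBr | starting material
29 | (3R,3aS,5R,6R,8R,8aR)-3,6-dimethyl-7-methylidene-8-[(triethylsilyl)oxy]-5-[(triisopropylsilyl)oxy]octahydro-2H-cyclohepta[b]furan-2-one | CC[Si](CC)(CC)O[C@H]1[C@@H]2OC(=O)[C@H](C)[C@@H]2C[C@@H](O[Si](C(C)C)(C(C)C)C(C)C)[C@H](C)C1=C | intermediate
30 | (3R,3aS,5R,6S,7R,8S,8aR)-7-hydroxy-7-(hydroxymethyl)-3,6-dimethyl-8-[(triethylsilyl)oxy]-5-[(triisopropylsilyl)oxy]octahydro-2H-cyclohepta[b]furan-2-one | CC[Si](CC)(CC)O[C@H]1[C@@H]2OC(=O)[C@H](C)[C@@H]2C[C@@H](O[Si](C(C)C)(C(C)C)C(C)C)[C@H](C)[C@@]1(O)CO | intermediate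
31 | (3R,3aS,5R,6S,7S,8S,8aR)-7-hydroxy-3,6-dimethyl-2-oxo-8-[(triethylsilyl)oxy]-5-[(triisopropylsilyl)oxy]octahydro-2H-cyclohepta[b]furan-7-carbaldehyde | CC[Si](CC)(CC)O[C@H]1[C@@H]2OC(=O)[C@H](C)[C@@H]2C[C@@H](O[Si](C(C)C)(C(C)C)C(C)C)[C@H](C)[C@@]1(O)C=O | intermediate
32 | (1E)-1-bromoprop-1-ene | C/C=C/Br | starting material
33 | (3R,3aS,5R,6S,7R,8S,8aR)-7-hydroxy-7-[(2E)-1-hydroxybut-2-en-1-yl]-3,6-dimethyl-8-[(triethylsilyl)oxy]-5-[(triisopropylsilyl)oxy]octahydro-2H-cyclohepta[b]furan-2-one (both side-chain carbinol epimers) | CC[Si](CC)(CC)O[C@H]1[C@@H]2OC(=O)[C@H](C)[C@@H]2C[C@@H](O[Si](C(C)C)(C(C)C)C(C)C)[C@H](C)[C@@]1(O)C(O)/C=C/C | intermediate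
34 | (3R,3aS,5R,6S,7S,8S,8aR)-7-[(2E)-but-2-enoyl]-7-hydroxy-3,6-dimethyl-8-[(triethylsilyl)oxy]-5-[(triisopropylsilyl)oxy]octahydro-2H-cyclohepta[b]furan-2-one | CC[Si](CC)(CC)O[C@H]1[C@@H]2OC(=O)[C@H](C)[C@@H]2C[C@@H](O[Si](C(C)C)(C(C)C)C(C)C)[C@H](C)[C@@]1(O)C(=O)/C=C/C | intermediate
35 | (3R,3aS,5R,6S,7S,8S,8aR)-7-[(2E)-but-2-enoyl]-7,8-dihydroxy-3,6-dimethyl-5-[(triisopropylsilyl)oxy]octahydro-2H-cyclohepta[b]furan-2-one | O[C@H]1[C@@H]2OC(=O)[C@H](C)[C@@H]2C[C@@H](O[Si](C(C)C)(C(C)C)C(C)C)[C@H](C)[C@@]1(O)C(=O)/C=C/C | intermediate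
36 | angelic acid, (2Z)-2-methylbut-2-enoic acid | C/C=C(/C)C(=O)O | starting material
37 | (2Z)-2-methylbut-2-enoic 2,4,6-trichlorobenzoic anhydride | C/C=C(/C)C(=O)OC(=O)c1c(Cl)cc(Cl)cc1Cl | intermediate
38 | (3R,3aS,5R,6S,7S,8S,8aR)-7-[(2E)-but-2-enoyl]-7-hydroxy-3,6-dimethyl-2-oxo-5-[(triisopropylsilyl)oxy]octahydro-2H-cyclohepta[b]furan-8-yl (2Z)-2-methylbut-2-enoate | C/C=C(/C)C(=O)O[C@H]1[C@@H]2OC(=O)[C@H](C)[C@@H]2C[C@@H](O[Si](C(C)C)(C(C)C)C(C)C)[C@H](C)[C@@]1(O)C(=O)/C=C/C | intermediate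
39 | (3R,3aS,5R,6S,7S,8S,8aR)-7-[(2E)-but-2-enoyl]-5,7-dihydroxy-3,6-dimethyl-2-oxooctahydro-2H-cyclohepta[b]furan-8-yl (2Z)-2-methylbut-2-enoate (CNP0183494.1) | C/C=C(/C)C(=O)O[C@H]1[C@@H]2OC(=O)[C@H](C)[C@@H]2C[C@@H](O)[C@H](C)[C@@]1(O)C(=O)/C=C/C | target

**Totals**
Total step count: 25. Longest linear sequence: 25 steps (1 → 39); the partners 3, 8, 16, 21, 28, 32 and 36 are bought.

**Steps most likely to fail, with fallbacks**

Step 16 (acid-triggered lactonisation of the epoxy ketone). Acyl migration or attack at C5 may compete. The fallback sets out from 24. The ketone is reduced with NaBH4/CeCl3·7H2O (MeOH, −40 °C) to the epoxy alcohol F1. The new hydroxyl is benzylated under neutral conditions (2-benzyloxy-1-methylpyridinium triflate, MgO, PhCF3, 85 °C) to give the benzyl ether F2. Treatment with CF3CO2H/CH2Cl2 then acts on an ordinary, non-participating 2,3-epoxy alcohol ether, which opens at the carbon remote from the oxygenated C1 and gives the benzyl-protected hydroxy lactone F3. Silylation (Et3SiCl, imidazole) gives the triethylsilyl ether F4, hydrogenolysis (H2, Pd(OH)2/C, EtOAc) frees the C1 alcohol F5, and Dess–Martin oxidation comes back to the route at 27.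

Step 19 (facial selectivity of the dihydroxylation). If OsO4 attacks the face syn to the C5 silyl ether, that face is the accessible one, and a carbon nucleophile can be delivered to it instead. The fallback sets out from 27. Addition of CH2=CHMgBr/CeCl3 (THF, −78 °C) gives the tertiary vinyl carbinol F6, and ozonolysis (O3, CH2Cl2/MeOH, −78 °C; Me2S) comes back to the route at 31, which also spares steps 18 and 20.

Step 24 (angeloylation of the hindered C5 alcohol without Z-to-E isomerisation). The fallback sets out from 35. Esterification with 2-[bis(2,2,2-trifluoroethoxy)phosphoryl]propanoic acid (EDC·HCl, DMAP, CH2Cl2) gives the phosphonopropanoate F7. A Still–Gennari olefination (KN(SiMe3)2, 18-crown-6, THF, −78 °C; CH3CHO) then builds the Z-alkene in place and comes back to the route at 38.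

**Further compounds**
F1 | step 16 | epoxy alcohol: ketone of 24 reduced to CH–OH (either epimer), other centres as in 24 | [C@H]12O[C@H]1[C@H]([C@@H](C)C(=O)OC(C)(C)C)C[C@@H](O[Si](C(C)C)(C(C)C)C(C)C)[C@H](C)C2O
F2 | step 16 | benzyl ether of F1 | [C@H]12O[C@H]1[C@H]([C@@H](C)C(=O)OC(C)(C)C)C[C@@H](O[Si](C(C)C)(C(C)C)C(C)C)[C@H](C)C2OCc1ccccc1
F3 | step 16 | (3R,3aS,5R,6R,8R,8aR)-7-(benzyloxy)-8-hydroxy-3,6-dimethyl-5-[(triisopropylsilyl)oxy]octahydro-2H-cyclohepta[b]furan-2-one (position 7 either epimer) | O[C@H]1[C@@H]2OC(=O)[C@H](C)[C@@H]2C[C@@H](O[Si](C(C)C)(C(C)C)C(C)C)[C@H](C)C1OCc1ccccc1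
F4 | step 16 | triethylsilyl ether of F3 at the 8-hydroxyl | CC[Si](CC)(CC)O[C@H]1[C@@H]2OC(=O)[C@H](C)[C@@H]2C[C@@H](O[Si](C(C)C)(C(C)C)C(C)C)[C@H](C)C1OCc1ccccc1
F5 | step 16 | 7-hydroxy compound from debenzylation of F4 (the alcohol corresponding to ketone 27) | CC[Si](CC)(CC)O[C@H]1[C@@H]2OC(=O)[C@H](C)[C@@H]2C[C@@H](O[Si](C(C)C)(C(C)C)C(C)C)[C@H](C)C1O
F6 | step 19 | 7-ethenyl-7-hydroxy analogue of 31 (vinyl on the face that carries the butenoyl group in the target) | CC[Si](CC)(CC)O[C@H]1[C@@H]2OC(=O)[C@H](C)[C@@H]2C[C@@H](O[Si](C(C)C)(C(C)C)C(C)C)[C@H](C)[C@@]1(O)C=C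
F7 | step 24 | 2-[bis(2,2,2-trifluoroethoxy)phosphoryl]propanoate of 35 at the 8-hydroxyl (phosphonate α-carbon either epimer) | CC(C(=O)O[C@H]1[C@@H]2OC(=O)[C@H](C)[C@@H]2C[C@@H](O[Si](C(C)C)(C(C)C)C(C)C)[C@H](C)[C@@]1(O)C(=O)/C=C/C)P(=O)(OCC(F)(F)F)OCC(F)(F)F
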